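**Assumptions.** Squalene-type numbering is used: left bicycle C2–C11 (C2 = CMe2, C3 = CHOAc, C6 = quaternary C, C7 = CH–O, C10 = C=CH2, C11 = CH), linker C12–C13, right bicycle C14–C23 (C14 = C–OH, C15 = CHMe, C18 = CH–O, C19 = quaternary C, C22 = C=O, C23 = CMe2). The SMILES corresponds to 3R,6S,7S,11R,14S,15S,18S,19R, with both bicycles trans-fused. Isopropenylmagnesium bromide is taken as a commercial solution.

## Retrosynthetic overview

1. Target ⇒ C22 alcohol oxidation and C10 ketone methylenation ⇒ radical Giese union at C12–C13 of iodohydrin 17 (right bicycle) with α-methylene ketone 14 (left bicycle).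
2. Both bicycles ⇒ one common trans-fused oxepane–cyclohexanone 10.
3. 10 ⇒ oxepane O–C2 bond by 7-exo alkoxymercuration of allylic alcohol 8.
4. Key disconnection: the C5–C6 (≡ C20–C19) bond at the quaternary ring-fusion carbon ⇒ Ti(III)-generated tertiary radical from epoxide 3 plus acrylonitrile, adding anti to the C7 oxygen.
5. Ring order: both cyclohexanes are bought as 2-methylcyclohexenone; the oxepane is closed once (step 6) on the common intermediate; no ring is formed after the union.

## Route

**Step 1**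
Reactants: 1, 2-methylcyclohex-2-en-1-one
Product: 2, 6-methyl-1,4-dioxaspiro[4.5]dec-6-ene
Conditions: (TMSOCH2)2, TMSOTf (cat.), CH2Cl2, −78 → −20 °C
Reagents that add atoms: 1,2-bis(trimethylsilyloxy)ethane, C[Si](C)(C)OCCO[Si](C)(C)C
Why: Noyori ketalisation masks the ketone without moving the alkene, so the later epoxide is not an α,β-epoxy ketone (which Ti(III) would only reduce).

**Step 2**
Reactants: 2
Product: 3, ethylene ketal of (1S,6S)-1-methyl-7-oxabicyclo[4.1.0]heptan-2-one
Conditions: ent-Shi ketone (L-fructose-derived, 0.3 equiv), Oxone, K2CO3, Bu4NHSO4, MeCN/DMM/aq. buffer pH 10.5, 0 °C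
Reagents that add atoms: Oxone (KHSO5), OOS(=O)(=O)[O-].[K+]
Why: Shi asymmetric epoxidation of a trisubstituted alkene (spiro transition state) sets C7 absolutely; the antipode is chosen by analogy with 1-substituted cyclohexenes, and whichever antipode gives (1S,6S) is used.

**Step 3 (key step)**
Reactants: 3; 4, acrylonitrile
Product: 5, 3-[(6R,7S)-7-hydroxy-6-methyl-1,4-dioxaspiro[4.5]decan-6-yl]propanenitrile
Conditions: Cp2TiCl2 (2.5 equiv), Zn dust, THF, rt; slow addition of 3 and 4 (6 equiv); aq. NaH2PO4
Reagents that add atoms: none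
Why: Nugent–RajanBabu Ti(III) epoxide opening gives the tertiary C6 radical, and Giese addition anti to the bulky C7–OTi group creates the quaternary centre with the chain trans to oxygen, as the trans-fused oxepane needs (a dione Michael/reduction sequence would be expected to give the cis isomer).

**Step 4**
Reactants: 5; 6, isopropenylmagnesium bromide
Product: 7, 5-[(6R,7S)-7-hydroxy-6-methyl-1,4-dioxaspiro[4.5]decan-6-yl]-2-methylpent-1-en-3-one
Conditions: 6 (3.5 equiv), CuBr·SMe2 (5 mol %), THF, 0 → 60 °C; then cold 10% aq. citric acid, 0 °C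
Reagents that add atoms: water, O
Why: Cu-catalysed Grignard addition to the nitrile gives the N-magnesio ketimine, which mild acid hydrolyses to the enone while the dioxolane survives.

**Step 5**
Reactants: 7
Product: 8, (3R)-5-[(6R,7S)-7-hydroxy-6-methyl-1,4-dioxaspiro[4.5]decan-6-yl]-2-methylpent-1-en-3-ol
Conditions: (S)-Me-CBS (0.2 equiv), catecholborane (2.5 equiv), toluene, −78 °C
Reagents that add atoms: none
Why: CBS reduction with the isopropenyl group as the large substituent gives the (R)-allylic alcohol, which sets C3 (and C22, later oxidised).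

**Step 6**
Reactants: 8
Product: 9, ethylene ketal of 10: (3R,5aR,9aS)-2,2,5a-trimethyloctahydrospiro[1-benzoxepine-6,2'-[1,3]dioxolan]-3-ol
Conditions: Hg(OCOCF3)2 (1.3 equiv), MeCN, −20 → 0 °C; then 3 M NaOH, NaBH4, 0 °C
Reagents that add atoms: none
Why: Reversible Markovnikov alkoxymercuration (7-exo-trig) puts the C7 oxygen on the tertiary carbon, and reductive demercuration turns CH2Hg into the second methyl, so C2 carries no stereocentre and the trans fusion comes from step 3.

**Step 7**
Reactants: 9
Product: 10, (3R,5aR,9aS)-3-hydroxy-2,2,5a-trimethyloctahydro-1-benzoxepin-6(2H)-one (common intermediate)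
Conditions: 1 M HCl, THF, rt
Reagents that add atoms: water, O
Why: Ketal hydrolysis; the β-alkoxy ketone cannot eliminate because the intervening carbon is quaternary.

**Step 8 (left branch)**
Reactants: 10
Product: 11, (3R,5aS,9aS)-2,2,5a-trimethyl-6-methylidenedecahydro-1-benzoxepin-3-ol
Conditions: Ph3PCH3Br (4 equiv), KOt-Bu (4 equiv), toluene, 90 °C
Reagents that add atoms: methylenetriphenylphosphorane, C=P(c1ccccc1)(c1ccccc1)c1ccccc1
Why: Forcing Wittig methylenation of the α-quaternary ketone; the new CH2 becomes C12 of the target.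

**Step 9**
Reactants: 11
Product: 12, (3R,5aS,9aS)-2,2,5a-trimethyl-6-methylidenedecahydro-1-benzoxepin-3-yl acetate
Conditions: Ac2O, pyridine, DMAP (cat.), CH2Cl2, rt
Reagents that add atoms: acetic anhydride, CC(=O)OC(C)=O
Why: Acetylation installs the C3 acetate now, so the two secondary carbinols (C3, C22) stay differentiated after the union.

**Step 10**
Reactants: 12
Product: 13, (3R,5aS,9aS)-7-hydroxy-2,2,5a-trimethyl-6-methylidenedecahydro-1-benzoxepin-3-yl acetate (C7 epimers, inconsequential)
Conditions: SeO2 (0.5 equiv), t-BuOOH (3 equiv), CH2Cl2, rt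
Reagents that add atoms: tert-butyl hydroperoxide, CC(C)(C)OO (oxygen delivered via SeO2, O=[Se]=O)
Why: SeO2 ene/[2,3] allylic oxidation; the only allylic C–H is at C10 because the other neighbour is quaternary.

**Step 11**
Reactants: 13
Product: 14, (3R,5aS,9aS)-2,2,5a-trimethyl-6-methylidene-7-oxodecahydro-1-benzoxepin-3-yl acetate
Conditions: Dess–Martin periodinane, NaHCO3, CH2Cl2, 0 °C → rt; used at once
Reagents that add atoms: none
Why: Oxidation of the allylic alcohol gives the α-methylene ketone (C10 ketone, C11=C12 acceptor).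

**Step 12 (right branch)**
Reactants: 10
Product: 15, (3R,5aR,7S,9aS)-3-hydroxy-2,2,5a,7-tetramethyloctahydro-1-benzoxepin-6(2H)-one
Conditions: LDA (2.2 equiv), THF, −78 °C; MeI (1.1 equiv), −78 → −20 °C; then NaOMe, MeOH, rt
Reagents that add atoms: iodomethane, CI
Why: Enolate methylation at the only enolisable position (C15); equilibration gives the equatorial methyl, which avoids the 1,3-diaxial clash with the angular methyl.

**Step 13**
Reactants: 15
Product: 16, (3R,5aS,7S,9aS)-2,2,5a,7-tetramethyl-6-methylidenedecahydro-1-benzoxepin-3-ol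
Conditions: Ph3PCH3Br, KOt-Bu, toluene, 110 °C
Reagents that add atoms: methylenetriphenylphosphorane, C=P(c1ccccc1)(c1ccccc1)c1ccccc1
Why: Wittig methylenation of the hindered ketone (as for 2,2,6-trimethylcyclohexanone); the new CH2 becomes C13.

**Step 14**
Reactants: 16
Product: 17, (3R,5aR,6S,7S,9aS)-6-(iodomethyl)-2,2,5a,7-tetramethyldecahydro-1-benzoxepine-3,6-diol
Conditions: NIS (1.2 equiv), THF/H2O 3:1, 0 °C, dark
Reagents that add atoms: N-iodosuccinimide, O=C1CCC(=O)N1I; water, O
Why: Markovnikov iodohydrin formation, with water attacking C14 axially and anti to the axial angular methyl (as in oxymercuration of methylenecyclohexanes), gives the axial 14-OH that carbonyl addition would not be expected to give; if selectivity is poor, mCPBA then MgI2 gives the same iodohydrin.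

**Step 15 (union)**
Reactants: 17; 14
Product: 18, the 10-oxo-22-hydroxy coupled seco-precursor (target skeleton with C10=O in place of C10=CH2 and (22R)-OH in place of the C22 ketone)
Conditions: 17 (1 equiv), 14 (1.5 equiv), (Me3Si)3SiH (1.5 equiv, slow addition), Et3B/air, toluene, rt; then DBU (0.2 equiv), CH2Cl2, rt
Reagents that add atoms: none
Why: Giese addition of the primary β-hydroxyalkyl radical (whose anion would β-eliminate) to the α-methylene ketone forms C12–C13, and base equilibration α to the C10 ketone puts the C11 chain equatorial (11R in the target).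

**Step 16**
Reactants: 18
Product: 19, 22-hydroxy precursor (target with (22R)-OH in place of the C22 ketone)
Conditions: Zn, CH2Br2, TiCl4 (Takai–Lombardo), THF/CH2Cl2, 0 °C → rt
Reagents that add atoms: dibromomethane, BrCBr
Why: Non-basic Takai–Lombardo methylenation converts the C10 ketone to the exocyclic alkene without epimerising C11 and leaves the acetate and free hydroxyls alone.

**Step 17**
Reactants: 19
Product: 20, target
Conditions: Dess–Martin periodinane, pyridine, CH2Cl2, 0 °C → rt
Reagents that add atoms: none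
Why: Only the secondary C22 alcohol can be oxidised (C14-OH is tertiary, C3 is acetylated), giving the target.

## Compound list

1 | 2-methylcyclohex-2-en-1-one | CC1=CCCCC1=O | starting material
2 | 6-methyl-1,4-dioxaspiro[4.5]dec-6-ene | CC1=CCCCC12OCCO2 | intermediate
3 | (1S,6S)-1-methyl-7-oxabicyclo[4.1.0]heptan-2-one ethylene ketal | C[C@]12O[C@H]1CCCC23OCCO3 | intermediate
4 | acrylonitrile | C=CC#N | starting material
5 | 3-[(6R,7S)-7-hydroxy-6-methyl-1,4-dioxaspiro[4.5]decan-6-yl]propanenitrile | N#CCC[C@]1(C)[C@@H](O)CCCC12OCCO2 | intermediate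
6 | isopropenylmagnesium bromide | C=C(C)[Mg]Br | starting material
7 | 5-[(6R,7S)-7-hydroxy-6-methyl-1,4-dioxaspiro[4.5]decan-6-yl]-2-methylpent-1-en-3-one | C=C(C)C(=O)CC[C@]1(C)[C@@H](O)CCCC12OCCO2 | intermediate
8 | (3R)-5-[(6R,7S)-7-hydroxy-6-methyl-1,4-dioxaspiro[4.5]decan-6-yl]-2-methylpent-1-en-3-ol | C=C(C)[C@H](O)CC[C@]1(C)[C@@H](O)CCCC12OCCO2 | intermediate
9 | (3R,5aR,9aS)-2,2,5a-trimethyloctahydrospiro[1-benzoxepine-6,2'-[1,3]dioxolan]-3-ol | CC1(C)O[C@H]2CCCC3(OCCO3)[C@]2(C)CC[C@H]1O | intermediate
10 | (3R,5aR,9aS)-3-hydroxy-2,2,5a-trimethyloctahydro-1-benzoxepin-6(2H)-one | CC1(C)O[C@H]2CCCC(=O)[C@]2(C)CC[C@H]1O | intermediate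
11 | (3R,5aS,9aS)-2,2,5a-trimethyl-6-methylidenedecahydro-1-benzoxepin-3-ol | CC1(C)O[C@H]2CCCC(=C)[C@]2(C)CC[C@H]1O | intermediate
12 | (3R,5aS,9aS)-2,2,5a-trimethyl-6-methylidenedecahydro-1-benzoxepin-3-yl acetate | CC1(C)O[C@H]2CCCC(=C)[C@]2(C)CC[C@H]1OC(C)=O | intermediate
13 | (3R,5aS,9aS)-7-hydroxy-2,2,5a-trimethyl-6-methylidenedecahydro-1-benzoxepin-3-yl acetate (C7 epimers) | CC1(C)O[C@H]2CCC(O)C(=C)[C@]2(C)CC[C@H]1OC(C)=O | intermediate
14 | (3R,5aS,9aS)-2,2,5a-trimethyl-6-methylidene-7-oxodecahydro-1-benzoxepin-3-yl acetate | CC1(C)O[C@H]2CCC(=O)C(=C)[C@]2(C)CC[C@H]1OC(C)=O | intermediate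
15 | (3R,5aR,7S,9aS)-3-hydroxy-2,2,5a,7-tetramethyloctahydro-1-benzoxepin-6(2H)-one | CC1(C)O[C@H]2CC[C@H](C)C(=O)[C@]2(C)CC[C@H]1O | intermediate
16 | (3R,5aS,7S,9aS)-2,2,5a,7-tetramethyl-6-methylidenedecahydro-1-benzoxepin-3-ol | CC1(C)O[C@H]2CC[C@H](C)C(=C)[C@]2(C)CC[C@H]1O | intermediate
17 | (3R,5aR,6S,7S,9aS)-6-(iodomethyl)-2,2,5a,7-tetramethyldecahydro-1-benzoxepine-3,6-diol | CC1(C)O[C@H]2CC[C@H](C)[C@@](O)(CI)[C@]2(C)CC[C@H]1O | intermediate
18 | 10-oxo-22-hydroxy coupled precursor (C10 ketone, 3-OAc, 14-OH, (22R)-OH) | O=C1CC[C@@H]2OC(C)(C)[C@H](OC(C)=O)CC[C@@]2(C)[C@@H]1CC[C@]1(O)[C@@H](C)CC[C@@H]2OC(C)(C)[C@H](O)CC[C@]21C | intermediate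
19 | 22-hydroxy precursor (target with (22R)-OH in place of C22=O) | C=C1CC[C@@H]2OC(C)(C)[C@H](OC(C)=O)CC[C@@]2(C)[C@@H]1CC[C@]1(O)[C@@H](C)CC[C@@H]2OC(C)(C)[C@H](O)CC[C@]21C | intermediate
20 | target | C=C1CC[C@@H]2OC(C)(C)[C@H](OC(C)=O)CC[C@@]2(C)[C@@H]1CC[C@]1(O)[C@@H](C)CC[C@@H]2OC(C)(C)C(=O)CC[C@]21C | target

## Totals and risks

Total steps: 17. Longest linear sequence: 14 (steps 1–7, 8–11, 15–17); the right branch is 13.

Steps most likely to fail:

1. **Step 6** (7-exo alkoxymercuration forming a hindered tertiary ether). Fallback: change the ring-closing bond from O–C2 to C7–O. Oxidise C7-OH to the ketone, carry C2 as a tertiary alcohol (for example from dihydroxylation of a homoprenyl side chain with C3-O protected), and close by Et3SiH/TMSOTf reductive etherification. Axial hydride delivery then gives the same trans fusion.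
2. **Step 3** (Ti(III) Giese at a tertiary radical flanked by a ketal; yield and anti selectivity). Fallback: generate the C6 radical by metal-hydride hydrogen-atom transfer instead. Isomerise epoxide 3 to the exocyclic allylic alcohol, silylate it, and couple with acrylonitrile under Fe(acac)3/PhSiH3, the bulky silyl ether directing anti addition.
3. **Step 15** (intermolecular Giese between two advanced fragments with a neopentyl-type radical). Fallback: polar union. Epoxidise 16 (mCPBA), open with PhSNa, oxidise to the β-hydroxy sulfone, add its dianion to enone 14 in a Michael reaction, then remove the sulfone with Na/Hg.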